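**Strategy.** The plan rests on closing the cyclobutane bond C10–C11 (longipinane numbering: C1 enone C=O, C11 its α-CH, C10 the CH3-bearing quaternary carbon, C9 the senecioate carbon). This bond is the centre of the 1,4-dioxygenated array O=C1–C11–C10–C9–O, between the six-membered enone ring and the cyclobutane. Its precursor is a bridgehead-silyloxy norbornene in which C10 is still bonded to C1, built by an intramolecular Diels–Alder reaction of a 5,5-disubstituted 1-silyloxycyclopenta-1,3-diene onto a tethered (E)-alkenylboronate. Fluoride then triggers retro-aldol cleavage of C1–C10, and the freed C9/C10 enolate alkylates C11. One operation converts bicyclo[2.2.1] into the bicyclo[3.1.1]heptenone.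

Key step: step 11

Remark on labels: atom labels are longipinane locants: C1 (C=O), C2=C3 (C3 bears CH3), C4 and C11 (ring-fusion CH; C11 is α to C1), C5 (cyclobutane CH bonded to C6(CH3)2), C7 (isovalerate), C8 (CH2), C9 (senecioate), C10 (quaternary, CH3).

Assumption: the (R)-SEGPHOS antipode is taken to give the (3R)-carbinol in step 1; if the sense of induction is the opposite, (S)-SEGPHOS is used instead.

Step 1
Reactants: 1 3,3-diethoxypropan-1-ol; 2 3-methylbuta-1,2-diene
Product: 3 (3R)-1,1-diethoxy-4,4-dimethylhex-5-en-3-ol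
Conditions: preformed cyclometalated catalyst [Ir(η3-C3H5)((R)-SEGPHOS)(C,O-4-cyano-3-nitrobenzoate)] (5 mol%), 2 (3 equiv), toluene, 60 °C, sealed tube
Reagents that add atoms: none
Why: Iridium-catalysed transfer-hydrogenative carbonyl tert-prenylation; the alcohol is dehydrogenated to the aldehyde, the allene becomes a 1,1-dimethylallyl iridium species that adds through a closed chair transition state, and the chiral bisphosphine sets C7 (3R) while the C6 gem-dimethyl carbon and the vinyl group are made at once.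

Step 2
Reactants: 3 (3R)-1,1-diethoxy-4,4-dimethylhex-5-en-3-ol
Product: 4 (3R)-1,1-diethoxy-3-[(4-methoxybenzyl)oxy]-4,4-dimethylhex-5-ene
Conditions: NaH, 4-methoxybenzyl chloride, Bu4NI (cat.), DMF, 0 °C to rt
Reagents that add atoms: 4-methoxybenzyl chloride, COc1ccc(CCl)cc1
Why: Williamson etherification of the hindered alkoxide with iodide catalysis; the PMB ether is chosen because a β-OPMB group should give high 1,3-anti induction in step 4 and can be removed oxidatively in step 12.

Step 3
Reactants: 4 (3R)-1,1-diethoxy-3-[(4-methoxybenzyl)oxy]-4,4-dimethylhex-5-ene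
Product: 5 (3R)-3-[(4-methoxybenzyl)oxy]-4,4-dimethylhex-5-enal
Conditions: 1 M aq. HCl (cat.), THF, rt
Reagents that add atoms: water, O
Why: Acid hydrolysis of an acyclic diethyl acetal, which should be much faster than loss of the PMB ether or β-elimination of the alkoxy group.

Step 4
Reactants: 5 (3R)-3-[(4-methoxybenzyl)oxy]-4,4-dimethylhex-5-enal; 6 3-methylcyclopent-2-en-1-one
Product: 9 5-[(1R,3R)-1-hydroxy-3-[(4-methoxybenzyl)oxy]-4,4-dimethylhex-5-en-1-yl]-3-methylcyclopent-2-en-1-one (both ring C5 epimers), via lithium dienolate 7 (not isolated), via silyl dienol ether 8 (not isolated)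
Conditions: 6, LiN(iPr)2 (LDA, 1.05 equiv), THF, −78 °C; Me3SiCl; solvent exchange to CH2Cl2; 5, BF3·OEt2, −78 °C; aq. NaHCO3
Reagents that add atoms: chlorotrimethylsilane, C[Si](C)(C)Cl (silicon is carried only in intermediate 8)
Why: Kinetic α′-deprotonation and O-silylation give the cross-conjugated silyl dienol ether, and its Mukaiyama aldol addition through an open transition state should follow the 1,3-anti induction of β-alkoxy aldehydes, which sets C9 (1R) anti to C7; the ring C5 configuration is erased in step 5.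

Step 5
Reactants: 9 5-[(1R,3R)-1-hydroxy-3-[(4-methoxybenzyl)oxy]-4,4-dimethylhex-5-en-1-yl]-3-methylcyclopent-2-en-1-one
Product: 11 (5S)-5-[(1R,3R)-1-hydroxy-3-[(4-methoxybenzyl)oxy]-4,4-dimethylhex-5-en-1-yl]-3,5-dimethylcyclopent-2-en-1-one, via dilithium dianion 10 (not isolated)
Conditions: LiN(iPr)2 (LDA, 2.3 equiv), THF, −78 to −30 °C; CH3I, DMPU, −78 to −40 °C; aq. NH4Cl
Reagents that add atoms: iodomethane, CI
Why: Fráter–Seebach-type alkylation; in the lithium-chelated aldolate–enolate the side chain on the carbinol carbon shields one enolate face, so CH3I should enter anti to it (CH3 anti to OH), which sets the quaternary C10 (5S) from C9, and the α′ C–H is held perpendicular to the ring carbonyl so that enolisation toward the aldolate is stereoelectronically allowed.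

Step 6
Reactants: 11 (5S)-5-[(1R,3R)-1-hydroxy-3-[(4-methoxybenzyl)oxy]-4,4-dimethylhex-5-en-1-yl]-3,5-dimethylcyclopent-2-en-1-one; 12 4,4,5,5-tetramethyl-2-vinyl-1,3,2-dioxaborolane
Product: 13 (5S)-5-[(1R,3R,5E)-1-hydroxy-3-[(4-methoxybenzyl)oxy]-4,4-dimethyl-6-(4,4,5,5-tetramethyl-1,3,2-dioxaborolan-2-yl)hex-5-en-1-yl]-3,5-dimethylcyclopent-2-en-1-one
Conditions: 12 (4 equiv), second-generation Hoveyda–Grubbs catalyst RuCl2(H2IMes)(=CH-C6H4-2-OiPr) (10 mol%), CH2Cl2, 40 °C
Reagents that add atoms: none
Why: Olefin cross-metathesis; the vinyl group next to the quaternary carbon does not homodimerise and should couple with the excess vinylboronate to the E-alkenylboronate under thermodynamic control, which fixes the dienophile geometry.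

Step 7
Reactants: 13 (5S)-5-[(1R,3R,5E)-1-hydroxy-3-[(4-methoxybenzyl)oxy]-4,4-dimethyl-6-(4,4,5,5-tetramethyl-1,3,2-dioxaborolan-2-yl)hex-5-en-1-yl]-3,5-dimethylcyclopent-2-en-1-one
Product: 16 tricyclic norbornene alcohol (bridgehead C1–OTBS; C2=C3 alkene with CH3 on C3; C10 as one-carbon bridge with its CH3 syn to the alkene; seven-membered ring C10–C9(OH)–C8–C7(OPMB)–C6(CH3)2–C5–C4 joined exo at C5; pinacolboryl endo on C11), via silylated triene 14 (not isolated), via bis-silyl cycloadduct 15 (not isolated)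
Conditions: Me3SiOTf (1.05 equiv), Et3N, CH2Cl2, −78 °C; tBuMe2SiOTf (1.5 equiv), −78 to 0 °C; cold aq. NaHCO3; toluene (0.01 M), BHT, 140 °C, sealed tube; then K2CO3 (cat.), MeOH, 0 °C
Reagents that add atoms: tert-butyldimethylsilyl trifluoromethanesulfonate, CC(C)(C)[Si](C)(C)OS(=O)(=O)C(F)(F)F; trimethylsilyl trifluoromethanesulfonate, C[Si](C)(C)OS(=O)(=O)C(F)(F)F (silicon is carried only in intermediates 14 and 15)
Why: O-silylation and γ-enolisation give a 5,5-disubstituted 1-silyloxycyclopentadiene that cannot undergo 1,5-hydrogen shifts, and in the intramolecular Diels–Alder reaction the tether on C10 lets the dienophile reach only one diene face, so C10 sets C1, C4, C5 and C11; the donor on C1, the boron on C11 and the bonding of neopentyl C5 to unsubstituted C4 give the regiochemistry, the E geometry places boron endo and the tether exo, and methanolysis removes only the trimethylsilyl ether.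

Step 8
Reactants: 16 tricyclic norbornene alcohol
Product: 17 tricyclic norbornene ketone (C9=O; bridgehead C1–OTBS; pinacolboryl endo on C11)
Conditions: Dess–Martin periodinane, CH2Cl2, 0 °C to rt
Reagents that add atoms: none
Why: Dess–Martin oxidation of the only free (secondary) alcohol under neutral conditions; the tertiary silyl ether keeps the strained bridgehead aldol C1(O)–C10–C9(=O) masked.

Step 9
Reactants: 17 tricyclic norbornene ketone
Product: 18 tricyclic norbornene hydroxy ketone (C11 endo OH; C9=O; bridgehead C1–OTBS)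
Conditions: NaBO3·4H2O, THF/H2O (1:1), rt
Reagents that add atoms: sodium perborate, [Na+].[Na+].O[B-]1(O)OO[B-](O)(O)OO1
Why: Oxidation of the C–B bond by perborate through a 1,2-boronate shift with retention, which gives the endo alcohol on C11; the mild medium should leave the β-silyloxy ketone intact.

Step 10
Reactants: 18 tricyclic norbornene hydroxy ketone
Product: 19 tricyclic norbornene mesylate (C11 endo OSO2CH3; C9=O; bridgehead C1–OTBS)
Conditions: CH3SO2Cl, Et3N, CH2Cl2, −20 °C
Reagents that add atoms: methanesulfonyl chloride, CS(=O)(=O)Cl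
Why: Mesylation through sulfene should reach the hindered endo alcohol and places the leaving group on the carbon that becomes α to the C1 ketone.

Step 11
Reactants: 19 tricyclic norbornene mesylate
Product: 21 (4R,5S,7R,10R,11R)-7-[(4-methoxybenzyl)oxy]longipin-2-ene-1,9-dione, via seco enolate 20 (not isolated)
Conditions: [(Me2N)3S][Me3SiF2] (TASF, 1.3 equiv), THF/DMF (10:1), −40 to 0 °C; pH 7 buffer
Reagents that add atoms: none
Why: Fluoride removes the bridgehead silyl group, the C1 alkoxide undergoes retro-aldol cleavage of C1–C10 through the C9 ketone (release of norbornene strain, formation of the C1 enone) to give regiospecifically the tetrasubstituted C9/C10 enolate, and this enolate displaces the mesylate on C11, now α to the C1 carbonyl, to form C10–C11. The closest known reaction types are the fluoride-triggered retro-aldol fragmentation of β-silyloxy ketones and the intramolecular enolate alkylation that gives bicyclo[3.1.1]heptanones. The cyclobutane closes 4-(enolexo)-exo-tet, and the same bond completes the six-membered enone ring C1–C2–C3–C4–C10–C11. C11 is inverted, because the enolate carbon is held on the exo side by C4 and attacks anti to the endo mesylate, and the C10 quaternary centre forms on the only enolate face that can reach C11 in the cis-fused bicycle. The step needs C- over O-alkylation and substitution over elimination: O-alkylation would require a trans double bond in a six-membered ring, and the only β-hydrogen (on C5) is cis to the mesylate. A direct 1,2-shift of C10 from C1 to C11, whose migrating bond is antiperiplanar to the endo leaving group, would lead to the same product.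

Step 12
Reactants: 21 (4R,5S,7R,10R,11R)-7-[(4-methoxybenzyl)oxy]longipin-2-ene-1,9-dione
Product: 22 (4R,5S,7R,10R,11R)-7-hydroxylongipin-2-ene-1,9-dione
Conditions: DDQ, CH2Cl2/pH 7 buffer (10:1), 0 °C to rt
Reagents that add atoms: none
Why: Oxidative PMB cleavage by benzylic hydride abstraction; the enone and the saturated ketone are inert to DDQ.

Step 13
Reactants: 22 (4R,5S,7R,10R,11R)-7-hydroxylongipin-2-ene-1,9-dione
Product: 23 (4R,5S,7R,9R,10R,11R)-9-hydroxy-7-(3-methylbutanoyloxy)longipin-2-en-1-one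
Conditions: 3-methylbutanal (6 equiv), SmI2 (0.3 equiv, 0.1 M in THF), THF, −10 °C, dark
Reagents that add atoms: 3-methylbutanal, CC(C)CC=O
Why: Evans–Tishchenko reduction; the samarium-bound hemiacetal of O7 with the aldehyde delivers hydride intramolecularly to the C9 carbonyl from the face of the C7–O bond, which should give the anti (trans) 1,3-diol monoester, so that C9 (R) is set, the isovalerate is placed on O7 and O9–H stays free, while the enone (no β-hydroxyl) is untouched.

Step 14
Reactants: 23 (4R,5S,7R,9R,10R,11R)-9-hydroxy-7-(3-methylbutanoyloxy)longipin-2-en-1-one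
Product: 24 (4R,5S,7R,9R,10R,11R)-7-(3-methylbutanoyloxy)-9-(3-methylbut-2-enoyloxy)longipin-2-en-1-one (CNP0335239.1)
Conditions: 3-methylbut-2-enoyl chloride, pyridine, DMAP (cat.), CH2Cl2, 0 °C to rt
Reagents that add atoms: 3-methylbut-2-enoyl chloride, CC(C)=CC(Cl)=O
Why: DMAP-catalysed acylation of the remaining hindered secondary alcohol; pyridine as a weak base should avoid deconjugation of the senecioyl group through a vinylketene.

**Compound list**

1 | 3,3-diethoxypropan-1-ol | OCCC(OCC)OCC | starting material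
2 | 3-methylbuta-1,2-diene | CC(C)=C=C | starting material
3 | (3R)-1,1-diethoxy-4,4-dimethylhex-5-en-3-ol | CCOC(OCC)C[C@@H](O)C(C)(C)C=C | intermediate
4 | (3R)-1,1-diethoxy-3-[(4-methoxybenzyl)oxy]-4,4-dimethylhex-5-ene | CCOC(OCC)C[C@@H](OCc1ccc(OC)cc1)C(C)(C)C=C | intermediate
5 | (3R)-3-[(4-methoxybenzyl)oxy]-4,4-dimethylhex-5-enal | O=CC[C@@H](OCc1ccc(OC)cc1)C(C)(C)C=C | intermediate
6 | 3-methylcyclopent-2-en-1-one | CC1=CC(=O)CC1 | starting material
7 | lithium 4-methylcyclopenta-1,3-dien-2-olate (kinetic α′-enolate of 6) | [Li+].CC1=CC([O-])=CC1 | intermediate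
8 | 4-methyl-2-(trimethylsilyloxy)cyclopenta-1,3-diene | CC1=CC(O[Si](C)(C)C)=CC1 | intermediate
9 | 5-[(1R,3R)-1-hydroxy-3-[(4-methoxybenzyl)oxy]-4,4-dimethylhex-5-en-1-yl]-3-methylcyclopent-2-en-1-one (ring C5 epimers) | CC1=CC(=O)C(C1)[C@H](O)C[C@@H](OCc2ccc(OC)cc2)C(C)(C)C=C | intermediate
10 | dilithium aldolate–dienolate of 9 | [Li+].[Li+].CC1=CC([O-])=C(C1)[C@H]([O-])C[C@@H](OCc2ccc(OC)cc2)C(C)(C)C=C | intermediate
11 | (5S)-5-[(1R,3R)-1-hydroxy-3-[(4-methoxybenzyl)oxy]-4,4-dimethylhex-5-en-1-yl]-3,5-dimethylcyclopent-2-en-1-one | O=C1C=C(C)C[C@@]1(C)[C@H](O)C[C@@H](OCc2ccc(OC)cc2)C(C)(C)C=C | intermediate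
12 | 4,4,5,5-tetramethyl-2-vinyl-1,3,2-dioxaborolane | C=CB1OC(C)(C)C(C)(C)O1 | starting material
13 | (5S)-5-[(1R,3R,5E)-1-hydroxy-3-[(4-methoxybenzyl)oxy]-4,4-dimethyl-6-(4,4,5,5-tetramethyl-1,3,2-dioxaborolan-2-yl)hex-5-en-1-yl]-3,5-dimethylcyclopent-2-en-1-one | O=C1C=C(C)C[C@@]1(C)[C@H](O)C[C@@H](OCc2ccc(OC)cc2)C(C)(C)/C=C/B3OC(C)(C)C(C)(C)O3 | intermediate
14 | silylated triene: (5S)-1-(tert-butyldimethylsilyloxy)-3,5-dimethylcyclopenta-1,3-diene carrying on C5 the (1R,3R,5E)-1-(trimethylsilyloxy)-3-(PMB-oxy)-4,4-dimethyl-6-(pinacolboryl)hex-5-enyl chain | CC(C)(C)[Si](C)(C)OC1=CC(C)=C[C@@]1(C)[C@H](O[Si](C)(C)C)C[C@@H](OCc2ccc(OC)cc2)C(C)(C)/C=C/B3OC(C)(C)C(C)(C)O3 | intermediate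
15 | bis-silyl cycloadduct: norbornene with bridgehead C1–OTBS, C9–OSiMe3, C7–OPMB, endo pinacolboryl on C11, tether exo on C5 | C[Si](C)(C)O[C@@H]1C[C@@H](OCc4ccc(OC)cc4)C(C)(C)[C@@H]2[C@@H](B5OC(C)(C)C(C)(C)O5)[C@@]3(O[Si](C)(C)C(C)(C)C)C=C(C)[C@@H]2[C@]31C | intermediate
16 | tricyclic norbornene alcohol (C9–OH, bridgehead C1–OTBS, C7–OPMB, endo pinacolboryl on C11) | O[C@@H]1C[C@@H](OCc4ccc(OC)cc4)C(C)(C)[C@@H]2[C@@H](B5OC(C)(C)C(C)(C)O5)[C@@]3(O[Si](C)(C)C(C)(C)C)C=C(C)[C@@H]2[C@]31C | intermediate
17 | tricyclic norbornene ketone (C9=O, bridgehead C1–OTBS, C7–OPMB, endo pinacolboryl on C11) | O=C1C[C@@H](OCc4ccc(OC)cc4)C(C)(C)[C@@H]2[C@@H](B5OC(C)(C)C(C)(C)O5)[C@@]3(O[Si](C)(C)C(C)(C)C)C=C(C)[C@@H]2[C@]31C | intermediate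
18 | tricyclic norbornene hydroxy ketone (C11 endo OH, C9=O, bridgehead C1–OTBS, C7–OPMB) | O=C1C[C@@H](OCc4ccc(OC)cc4)C(C)(C)[C@@H]2[C@@H](O)[C@@]3(O[Si](C)(C)C(C)(C)C)C=C(C)[C@@H]2[C@]31C | intermediate
19 | tricyclic norbornene mesylate (C11 endo OSO2CH3, C9=O, bridgehead C1–OTBS, C7–OPMB) | O=C1C[C@@H](OCc4ccc(OC)cc4)C(C)(C)[C@@H]2[C@@H](OS(C)(=O)=O)[C@@]3(O[Si](C)(C)C(C)(C)C)C=C(C)[C@@H]2[C@]31C | intermediate
20 | seco enolate: cis-fused bicyclo[5.4.0]undecadienone with C9/C10 enolate, C1 enone and C11 mesylate, tris(dimethylamino)sulfonium salt | CC1=CC(=O)[C@H](OS(C)(=O)=O)[C@H]2C(C)(C)[C@H](OCc3ccc(OC)cc3)CC([O-])=C(C)[C@@H]12.CN(C)[S+](N(C)C)N(C)C | intermediate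
21 | (4R,5S,7R,10R,11R)-7-[(4-methoxybenzyl)oxy]longipin-2-ene-1,9-dione | O=C1C[C@@H](OCc4ccc(OC)cc4)C(C)(C)[C@@H]2[C@H]3C(=O)C=C(C)[C@@H]2[C@]31C | intermediate
22 | (4R,5S,7R,10R,11R)-7-hydroxylongipin-2-ene-1,9-dione | O=C1C[C@@H](O)C(C)(C)[C@@H]2[C@H]3C(=O)C=C(C)[C@@H]2[C@]31C | intermediate
23 | (4R,5S,7R,9R,10R,11R)-9-hydroxy-7-(3-methylbutanoyloxy)longipin-2-en-1-one | O[C@@H]1C[C@@H](OC(=O)CC(C)C)C(C)(C)[C@@H]2[C@H]3C(=O)C=C(C)[C@@H]2[C@]31C | intermediate
24 | (4R,5S,7R,9R,10R,11R)-7-(3-methylbutanoyloxy)-9-(3-methylbut-2-enoyloxy)longipin-2-en-1-one (CNP0335239.1; 7,9-trans) | CC(C)=CC(=O)O[C@@H]1C[C@@H](OC(=O)CC(C)C)C(C)(C)[C@@H]2[C@H]3C(=O)C=C(C)[C@@H]2[C@]31C | target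

Total step count: 14
Longest linear sequence: 14 steps (1 to 24; 2, 6 and 12 are commercial)

**Steps most likely to fail**

Step 7. The tethered cycloaddition may not take place before the silyl dienol ether decomposes, because bond formation at the neopentyl carbon C5 is slow and a pinacol boronate activates the alkene only weakly. Enolisation toward the C3 methyl group instead of C4 would also give an unreactive cross-conjugated isomer. The fallback changes the dienophile, not the conditions. It sets out from 13: NaIO4/NH4OAc (acetone/H2O) should cleave the pinacol ester to the alkenylboronic acid F1, and catechol (MgSO4, CH2Cl2) should give the benzodioxaborole F2, whose boron is less shielded and more Lewis acidic. Silylation as in step 7 should give the silylated triene F3 (not isolated), expected to cyclise at lower temperature to the catechol boronate cycloadduct F4 (not isolated). Pinacol then exchanges the boron ligand to give 15, and K2CO3/MeOH returns the route to 16.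

Step 11. The enolate may be protonated, or may take a proton from C8, before it alkylates C11; the C8 enolate would then lose the C7 ether by β-elimination. The fallback avoids a free enolate. It sets out from 18: Tf2O and 2,6-di-tert-butyl-4-methylpyridine (CH2Cl2, −78 to 0 °C) should give the endo triflate F5 (not isolated). Its C1–C10 bond is antiperiplanar to the leaving group and should migrate to C11 with push from the silyloxy group (semipinacol rearrangement of a 2-sulfonyloxy silyl ether, as known for bridgehead-oxygenated bicyclo[2.2.2]octenyl sulfonates). This returns the route to 21.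

Step 5. Deprotonation of the lithium aldolate at the γ-position (C4) instead of C10, or retro-aldol cleavage, would erode regio- and stereocontrol of the methylation. The fallback installs the methyl group before the aldol. It sets out from 6: LDA and CH3I should give 3,5-dimethylcyclopent-2-en-1-one F6, whose kinetic silyl dienol ether F7 undergoes the same BF3·OEt2 aldol addition with 5. The quaternary centre then forms in the open transition state with little control, so 11 has to be separated by chromatography from its ring C5 epimer F8 (C9 stays anti to C7 in both). The route is rejoined at 11.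

Further compounds
F1 | step 7 | [(1E,4R,6R)-6-hydroxy-4-[(4-methoxybenzyl)oxy]-3,3-dimethyl-6-[(1S)-1,3-dimethyl-2-oxocyclopent-3-en-1-yl]hex-1-en-1-yl]boronic acid | O=C1C=C(C)C[C@@]1(C)[C@H](O)C[C@@H](OCc2ccc(OC)cc2)C(C)(C)/C=C/B(O)O
F2 | step 7 | catechol ester (1,3,2-benzodioxaborole) of F1 | O=C1C=C(C)C[C@@]1(C)[C@H](O)C[C@@H](OCc2ccc(OC)cc2)C(C)(C)/C=C/B3Oc4ccccc4O3
F3 | step 7 | silylated triene with benzodioxaborole (C1–OTBS dienol ether, C9–OSiMe3) | CC(C)(C)[Si](C)(C)OC1=CC(C)=C[C@@]1(C)[C@H](O[Si](C)(C)C)C[C@@H](OCc2ccc(OC)cc2)C(C)(C)/C=C/B3Oc4ccccc4O3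
F4 | step 7 | bis-silyl cycloadduct with endo benzodioxaborole on C11 | C[Si](C)(C)O[C@@H]1C[C@@H](OCc4ccc(OC)cc4)C(C)(C)[C@@H]2[C@@H](B5Oc6ccccc6O5)[C@@]3(O[Si](C)(C)C(C)(C)C)C=C(C)[C@@H]2[C@]31C
F5 | step 11 | tricyclic norbornene triflate (C11 endo OSO2CF3, C9=O, bridgehead C1–OTBS, C7–OPMB) | O=C1C[C@@H](OCc4ccc(OC)cc4)C(C)(C)[C@@H]2[C@@H](OS(=O)(=O)C(F)(F)F)[C@@]3(O[Si](C)(C)C(C)(C)C)C=C(C)[C@@H]2[C@]31C
F6 | step 5 | 3,5-dimethylcyclopent-2-en-1-one | CC1=CC(=O)C(C)C1
F7 | step 5 | 1,4-dimethyl-2-(trimethylsilyloxy)cyclopenta-1,3-diene | CC1=CC(O[Si](C)(C)C)=C(C)C1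
F8 | step 5 | (5R)-5-[(1R,3R)-1-hydroxy-3-[(4-methoxybenzyl)oxy]-4,4-dimethylhex-5-en-1-yl]-3,5-dimethylcyclopent-2-en-1-one | O=C1C=C(C)C[C@]1(C)[C@H](O)C[C@@H](OCc2ccc(OC)cc2)C(C)(C)C=C
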